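**Assumption:** atom labels C1–C25 follow the heavy-atom order of the target SMILES (O9, N23, C24 = N‑CH3, carboxyl oxygens unnumbered) and are kept for all intermediates; ring C = C13–C17, ring D = C14/C15/C18/C20/C21.

This route is a paper proposal; none of it has been run, and the selectivities stated are predictions.

## Retrosynthetic overview

1. Target ⇐ methyl ester 39 ⇐ δ‑hydroxy ketone 37 (dihydropyran by cyclodehydration, last ring); C15‑H/C18‑H are set late by face‑selective hydrogenation of dienoate 34.
2. Spiro C7 ⇐ bridging aldehyde 28: crossed aldol with formaldehyde (C8), then aldol with 3‑methylbutan‑2‑one (C4–C6 and the isopropyl group).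
3. Seven‑membered ring ⇐ intramolecular enolate alkylation (C10–C11) of spiro‑piperidone 20; ring C ⇐ McMurry coupling of 1,5‑diketone 17.
4. 17 ⇐ Michael addition of ring‑D β‑keto ester 14 to enone 5; ring D ⇐ Dieckmann cyclisation of 13.
5. C21 (first stereocentre) ⇐ enantioselective intermolecular Michael addition of piperidone β‑keto ester 6 to acrolein 7. Ring order: piperidine (bought) → D → C → seven‑membered → dihydropyran.

## Route

**Step 1**
Reactants: 1 3-((tert-butyldimethylsilyl)oxy)propan-1-ol
Product: 2 3-((tert-butyldimethylsilyl)oxy)propanal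
Conditions: Dess–Martin periodinane, CH2Cl2, 0 °C → rt
Reagents that add atoms: none
Why: Dess–Martin oxidation takes the primary alcohol to the aldehyde without touching the silyl ether.

**Step 2**
Reactants: 2 3-((tert-butyldimethylsilyl)oxy)propanal; 3 vinylmagnesium bromide
Product: 4 5-((tert-butyldimethylsilyl)oxy)pent-1-en-3-ol
Conditions: CH2=CHMgBr, THF, −78 → 0 °C; aq. NH4Cl
Reagents that add atoms: none
Why: Grignard 1,2‑addition gives the racemic allylic alcohol, whose stereocentre is removed in step 3.

**Step 3**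
Reactants: 4 5-((tert-butyldimethylsilyl)oxy)pent-1-en-3-ol
Product: 5 5-((tert-butyldimethylsilyl)oxy)pent-1-en-3-one
Conditions: Dess–Martin periodinane, CH2Cl2, 0 °C → rt (used fresh)
Reagents that add atoms: none
Why: Dess–Martin oxidation of the allylic alcohol gives the vinyl ketone Michael acceptor that carries C11–C13, C16 and C17.

**Step 4**
Reactants: 6 1-tert-butyl 3-methyl 4-oxopiperidine-1,3-dicarboxylate; 7 acrolein
Product: 8 (S)-Michael adduct aldehyde
Conditions: 9-O-(phenanthren-9-yl)cupreidine (10 mol %), CH2Cl2, −24 °C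
Reagents that add atoms: none
Why: Bifunctional cinchona‑catalysed intermolecular Michael addition of the β‑keto ester to acrolein forms C21–C20 and sets quaternary C21 (S in 8) by hydrogen‑bond‑directed attack on one enolate face; the quinidine‑derived catalyst is assumed to give S, and its cupreine pseudoenantiomer is used if the sense is reversed.

**Step 5**
Reactants: 8 (S)-Michael adduct aldehyde
Product: 9 (S)-carboxylic acid
Conditions: NaClO2, NaH2PO4, 2-methylbut-2-ene, tBuOH/H2O, 0 °C → rt
Reagents that add atoms: sodium chlorite, [Na+].[O-]Cl=O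
Why: Pinnick oxidation converts the aldehyde (C19) to the acid without touching the non‑enolisable‑at‑C21 β‑keto ester.

**Step 6**
Reactants: 9 (S)-carboxylic acid
Product: 10 (S)-keto diester
Conditions: MeI, K2CO3, DMF, rt
Reagents that add atoms: iodomethane, CI
Why: SN2 O‑methylation of the carboxylate gives the methyl ester that later becomes the C19 carboxyl.

**Step 7**
Reactants: 10 (S)-keto diester
Product: 11 (S)-ketal diester
Conditions: ethylene glycol, PPTS (cat.), benzene, reflux (Dean–Stark)
Reagents that add atoms: ethylene glycol, OCCO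
Why: Acid‑catalysed ketalisation masks the C7 ketone so that the following enolate and low‑valent titanium steps address only the intended carbonyls.

**Step 8**
Reactants: 11 (S)-ketal diester; 12 benzyl bromoacetate
Product: 13 ketal triester
Conditions: LiN(iPr)2, THF, −78 °C; then 12, −78 → −40 °C
Reagents that add atoms: none
Why: Ester enolate alkylation (SN2) at C18, the only enolisable position, attaches C15/C16; the C18 stereocentre formed is inconsequential because it is erased in step 18.

**Step 9**
Reactants: 13 ketal triester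
Product: 14 ring-D spiro β-keto ester
Conditions: KOtBu, THF, 0 °C; AcOH quench
Reagents that add atoms: none
Why: Dieckmann condensation (5‑exo attack of the C15 enolate on the C14 ester) closes ring D and is driven by formation of the β‑keto ester enolate.

**Step 10**
Reactants: 14 ring-D spiro β-keto ester; 5 5-((tert-butyldimethylsilyl)oxy)pent-1-en-3-one
Product: 15 Michael adduct with quaternary C15
Conditions: Cs2CO3 (10 mol %), MeCN, 0 °C → rt
Reagents that add atoms: none
Why: Base‑catalysed intermolecular Michael addition of the doubly activated C15–H to the vinyl ketone joins the two fragments regioselectively (C15–C16 bond).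

**Step 11**
Reactants: 15 Michael adduct with quaternary C15
Product: 17 ring-D 1,5-diketone, via β-keto acid 16 (not isolated)
Conditions: H2 (1 atm), Pd/C (10 wt %), EtOAc, rt; then toluene, 80 °C
Reagents that add atoms: none
Why: Hydrogenolysis of the benzyl ester followed by thermal decarboxylation of the β‑keto acid removes the activating group under neutral conditions that avoid aldol cyclisation of the 1,5‑diketone.

**Step 12**
Reactants: 17 ring-D 1,5-diketone
Product: 18 tricyclic alkene
Conditions: TiCl3(DME)1.5, Zn–Cu couple, DME, reflux, slow addition (high dilution)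
Reagents that add atoms: none
Why: Intramolecular McMurry coupling of the C13 and C14 ketones closes ring C and forms the tetrasubstituted C13=C14 alkene directly, with no oxygen left on C17.

**Step 13**
Reactants: 18 tricyclic alkene
Product: 19 keto alcohol
Conditions: HCl (2 M aq.), THF, 40 °C
Reagents that add atoms: water, O
Why: Acid hydrolysis removes the dioxolane and the primary silyl ether in one operation while the Boc group survives dilute aqueous acid.

**Step 14**
Reactants: 19 keto alcohol
Product: 20 keto iodide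
Conditions: I2, PPh3, imidazole, CH2Cl2, 0 °C
Reagents that add atoms: iodine, II
Why: Appel iodination converts the primary alcohol at C11 into the electrophile for ring closure.

**Step 15**
Reactants: 20 keto iodide
Product: 21 bridged tetracyclic ketone
Conditions: KN(SiMe3)2, THF (0.005 M), −78 → 0 °C
Reagents that add atoms: none
Why: Intramolecular alkylation of the only possible ketone enolate (C10) by the primary iodide closes the seven‑membered ring; the cis alkene holds the chain next to C21 and the bridge can only form in one sense, which fixes C10.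

**Step 16**
Reactants: 21 bridged tetracyclic ketone
Product: 22 exocyclic alkene
Conditions: Ph3PCH3Br, KOtBu, toluene, 90 °C
Reagents that add atoms: methyltriphenylphosphonium bromide, C[P+](c1ccccc1)(c1ccccc1)c1ccccc1.[Br-]
Why: Wittig methylenation of the non‑enolisable bridging ketone introduces C6 with a ylide too weakly basic to deprotonate the ester.

**Step 17**
Reactants: 22 exocyclic alkene
Product: 23 α-phenylselanyl ester
Conditions: KN(SiMe3)2, THF, −78 °C; then PhSeBr
Reagents that add atoms: benzeneselenenyl bromide, Br[Se]c1ccccc1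
Why: Selenenylation of the ester enolate at C18 (the only acidic C–H) occurs anti to the C16 substituent, placing selenium syn to H15.

**Step 18**
Reactants: 23 α-phenylselanyl ester
Product: 25 dienoate, via selenoxide 24 (not isolated)
Conditions: mCPBA, CH2Cl2, −78 °C; then iPr2NH, −78 °C → rt
Reagents that add atoms: none
Why: Selenoxide syn‑elimination towards the allylic C15–H gives the conjugated C13=C14–C15=C18 dienoate and thereby erases the uncontrolled C15 and C18 centres.

**Step 19**
Reactants: 25 dienoate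
Product: 27 primary alcohol, via B-alkyl-9-BBN adduct 26 (not isolated)
Conditions: 9-BBN, THF, rt → 50 °C; then H2O2 (30 %), NaOH (1 M), 0 °C
Reagents that add atoms: hydrogen peroxide, OO
Why: Anti‑Markovnikov hydroboration–oxidation engages only the 1,1‑disubstituted exocyclic alkene; the tetrasubstituted and electron‑poor alkenes are inert, and the C7–H centre formed is erased in step 21.

**Step 20**
Reactants: 27 primary alcohol
Product: 28 bridging aldehyde
Conditions: Dess–Martin periodinane, CH2Cl2, rt
Reagents that add atoms: none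
Why: Dess–Martin oxidation gives the α‑branched aldehyde whose enol is the C7 nucleophile.

**Step 21**
Reactants: 28 bridging aldehyde
Product: 29 hydroxymethyl aldehyde
Conditions: CH2O (37 % aq.), K2CO3 (0.2 equiv), MeOH/THF, 40 °C
Reagents that add atoms: formaldehyde, C=O
Why: Crossed aldol with formaldehyde creates quaternary C7; formaldehyde is predicted to approach the exocyclic enolate over the cycloheptene bridge (sp2 C14, one axial H) rather than over the piperidine bridge (two axial H), so CH2OH (C8) ends syn to the alkene bridge and CHO (C6) on the nitrogen side.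

**Step 22**
Reactants: 29 hydroxymethyl aldehyde
Product: 30 silyl ether aldehyde
Conditions: TBSCl, imidazole, DMF, rt
Reagents that add atoms: tert-butyldimethylsilyl chloride, CC(C)(C)[Si](C)(C)Cl
Why: Silylation blocks retro‑aldol loss of formaldehyde and later hydroxyl‑directed hydrogenation, and adds bulk on the face of ring D that must be shielded.

**Step 23**
Reactants: 30 silyl ether aldehyde; 31 3-methylbutan-2-one
Product: 32 β-hydroxy ketone
Conditions: 31, LiN(iPr)2, THF, −78 °C; then 30, −78 °C; aq. NH4Cl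
Reagents that add atoms: none
Why: Intermolecular aldol addition of the kinetic (methyl‑side) lithium enolate to the non‑enolisable neopentyl aldehyde forms C5–C6; the carbinol centre is removed in step 24.

**Step 24**
Reactants: 32 β-hydroxy ketone
Product: 34 E-enone, via mesylate 33 (not isolated)
Conditions: MsCl, Et3N, CH2Cl2, 0 °C; then DBU, rt
Reagents that add atoms: none
Why: Mesylation and E1cB elimination give the E‑enone, completing the C4–C6 chain at the correct oxidation level.

**Step 25**
Reactants: 34 E-enone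
Product: 35 saturated keto ester
Conditions: H2 (60 bar), [Rh(nbd)(dppb)]BF4 (10 mol %), CH2Cl2, rt
Reagents that add atoms: none
Why: Homogeneous hydrogenation reduces the enone C=C and the α,β‑bond of the dienoate (C13=C14, flanked by quaternary C21, is inert); both hydrogens add to the ring‑D face away from the C7 bridge and its CH2OTBS group, setting C15 and C18 cis as in the target.

**Step 26**
Reactants: 35 saturated keto ester
Product: 36 amino hydroxy ketone
Conditions: HCl (4 M in 1,4-dioxane), then H2O, rt; NaHCO3 work-up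
Reagents that add atoms: none
Why: Acidolysis removes the Boc group and the silyl ether together; the product (in equilibrium with its lactol) has no epimerisable centre under these conditions.

**Step 27**
Reactants: 36 amino hydroxy ketone
Product: 37 N-methyl amino hydroxy ketone
Conditions: CH2O (37 % aq.), NaBH(OAc)3, AcOH, ClCH2CH2Cl, rt
Reagents that add atoms: formaldehyde, C=O
Why: Reductive amination methylates the secondary amine while NaBH(OAc)3 leaves the hindered ketone untouched.

**Step 28**
Reactants: 37 N-methyl amino hydroxy ketone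
Product: 39 target methyl ester, via cyclic hemiketal 38 (not isolated)
Conditions: camphorsulfonic acid (1.1 equiv), PPTS (0.2 equiv), 4 Å molecular sieves, toluene, 90 °C; Et3N quench
Reagents that add atoms: none
Why: Acid‑catalysed cyclodehydration of the δ‑hydroxy ketone through the six‑membered hemiketal gives the endocyclic enol ether, with the amine buffered as its sulfonate salt.

**Step 29**
Reactants: 39 target methyl ester
Product: 40 CNP0237695.1
Conditions: Me3SnOH, ClCH2CH2Cl, 80 °C; then aq. KF, pH 7 phosphate buffer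
Reagents that add atoms: trimethyltin hydroxide, C[Sn](C)(C)O
Why: Neutral trimethyltin hydroxide ester cleavage frees the acid without epimerising C18 or hydrolysing the enol ether.

## Compound list

1 | 3-((tert-butyldimethylsilyl)oxy)propan-1-ol | OCCCO[Si](C)(C)C(C)(C)C | starting material
2 | 3-((tert-butyldimethylsilyl)oxy)propanal | O=CCCO[Si](C)(C)C(C)(C)C | intermediate
3 | vinylmagnesium bromide | C=C[Mg]Br | starting material
4 | 5-((tert-butyldimethylsilyl)oxy)pent-1-en-3-ol (racemic) | C=CC(O)CCO[Si](C)(C)C(C)(C)C | intermediate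
5 | 5-((tert-butyldimethylsilyl)oxy)pent-1-en-3-one | C=CC(=O)CCO[Si](C)(C)C(C)(C)C | intermediate
6 | 1-tert-butyl 3-methyl 4-oxopiperidine-1,3-dicarboxylate (racemic, enolisable) | COC(=O)C1CN(C(=O)OC(C)(C)C)CCC1=O | starting material
7 | acrolein (prop-2-enal) | C=CC=O | starting material
8 | 1-tert-butyl 3-methyl (3S)-4-oxo-3-(3-oxopropyl)piperidine-1,3-dicarboxylate | COC(=O)[C@@]1(CCC=O)CN(C(=O)OC(C)(C)C)CCC1=O | intermediate
9 | 3-[(3S)-1-(tert-butoxycarbonyl)-3-(methoxycarbonyl)-4-oxopiperidin-3-yl]propanoic acid | COC(=O)[C@@]1(CCC(=O)O)CN(C(=O)OC(C)(C)C)CCC1=O | intermediate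
10 | 1-tert-butyl 3-methyl (3S)-3-(3-methoxy-3-oxopropyl)-4-oxopiperidine-1,3-dicarboxylate | COC(=O)[C@@]1(CCC(=O)OC)CN(C(=O)OC(C)(C)C)CCC1=O | intermediate
11 | 8-tert-butyl 6-methyl (6S)-6-(3-methoxy-3-oxopropyl)-1,4-dioxa-8-azaspiro[4.5]decane-6,8-dicarboxylate | COC(=O)[C@@]1(CCC(=O)OC)CN(C(=O)OC(C)(C)C)CCC12OCCO2 | intermediate
12 | benzyl bromoacetate | BrCC(=O)OCc1ccccc1 | starting material
13 | 8-tert-butyl 6-methyl (6S)-6-[4-(benzyloxy)-2-(methoxycarbonyl)-4-oxobutyl]-1,4-dioxa-8-azaspiro[4.5]decane-6,8-dicarboxylate (both C18 epimers) | COC(=O)[C@@]1(CC(CC(=O)OCc2ccccc2)C(=O)OC)CN(C(=O)OC(C)(C)C)CCC13OCCO3 | intermediate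
14 | ring-D spiro β-keto ester: cyclopentanone (C14=O) spiro at C21 to the N-Boc piperidine C7-dioxolane, CO2Bn on C15, CO2Me on C18 (C21 as in 8; C15/C18 epimers) | O=C1C(C(=O)OCc2ccccc2)C(C(=O)OC)C[C@@]13CN(C(=O)OC(C)(C)C)CCC34OCCO4 | intermediate
15 | as 14 with C15 also carrying CH2CH2C(=O)CH2CH2OTBS (C15/C18 epimers) | O=C1C(CCC(=O)CCO[Si](C)(C)C(C)(C)C)(C(=O)OCc2ccccc2)C(C(=O)OC)C[C@@]13CN(C(=O)OC(C)(C)C)CCC34OCCO4 | intermediate
16 | β-keto acid: as 15 with CO2H in place of CO2Bn | O=C1C(CCC(=O)CCO[Si](C)(C)C(C)(C)C)(C(=O)O)C(C(=O)OC)C[C@@]13CN(C(=O)OC(C)(C)C)CCC34OCCO4 | intermediate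
17 | ring-D 1,5-diketone: C15 bears H and the 3-oxo-5-(TBS-oxy)pentyl chain (C15/C18 epimers) | O=C1C(CCC(=O)CCO[Si](C)(C)C(C)(C)C)C(C(=O)OC)C[C@@]13CN(C(=O)OC(C)(C)C)CCC34OCCO4 | intermediate
18 | tricyclic alkene: rings C and D (bicyclo[3.3.0]oct-1-ene, C13=C14) spiro at C21 to the piperidine ketal; CH2CH2OTBS on C13, CO2Me on C18 (C15/C18 epimers) | CC(C)(C)[Si](C)(C)OCCC1=C2C(CC1)C(C(=O)OC)C[C@@]23CN(C(=O)OC(C)(C)C)CCC34OCCO4 | intermediate
19 | keto alcohol: as 18 with free C7 ketone and CH2CH2OH on C13 | OCCC1=C2C(CC1)C(C(=O)OC)C[C@@]23CN(C(=O)OC(C)(C)C)CCC3=O | intermediate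
20 | keto iodide: as 19 with CH2CH2I on C13 | ICCC1=C2C(CC1)C(C(=O)OC)C[C@@]23CN(C(=O)OC(C)(C)C)CCC3=O | intermediate
21 | bridged tetracyclic ketone: C10–C11 closed, N-Boc-3-azabicyclo[4.3.1]dec-7-en-10-one fused to rings C and D (C15/C18 epimers) | O=C2[C@@H]1CCC3=C4C(CC3)C(C(=O)OC)C[C@@]42CN(C(=O)OC(C)(C)C)C1 | intermediate
22 | exocyclic alkene: as 21 with C7=CH2 | C=C2[C@@H]1CCC3=C4C(CC3)C(C(=O)OC)C[C@@]42CN(C(=O)OC(C)(C)C)C1 | intermediate
23 | α-phenylselanyl ester: as 22 with SePh on C18 | C=C2[C@@H]1CCC3=C4C(CC3)C([Se]c5ccccc5)(C(=O)OC)C[C@@]42CN(C(=O)OC(C)(C)C)C1 | intermediate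
24 | selenoxide of 23 | C=C2[C@@H]1CCC3=C4C(CC3)C([Se](=O)c5ccccc5)(C(=O)OC)C[C@@]42CN(C(=O)OC(C)(C)C)C1 | intermediate
25 | dienoate: C13=C14–C15=C18–CO2Me, C7=CH2 | C=C2[C@@H]1CCC3=C4C(CC3)=C(C(=O)OC)C[C@@]42CN(C(=O)OC(C)(C)C)C1 | intermediate
26 | B-alkyl-9-BBN adduct (boron on the former methylene carbon) | C(B5C6CCCC5CCC6)C2[C@@H]1CCC3=C4C(CC3)=C(C(=O)OC)C[C@@]42CN(C(=O)OC(C)(C)C)C1 | intermediate
27 | primary alcohol: C7(H)–CH2OH | OCC2[C@@H]1CCC3=C4C(CC3)=C(C(=O)OC)C[C@@]42CN(C(=O)OC(C)(C)C)C1 | intermediate
28 | bridging aldehyde: C7(H)–CHO | O=CC2[C@@H]1CCC3=C4C(CC3)=C(C(=O)OC)C[C@@]42CN(C(=O)OC(C)(C)C)C1 | intermediate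
29 | hydroxymethyl aldehyde: quaternary C7 with CH2OH syn to the cycloheptene bridge and CHO on the nitrogen side | O=C[C@@]2(CO)[C@@H]1CCC3=C4C(CC3)=C(C(=O)OC)C[C@@]42CN(C(=O)OC(C)(C)C)C1 | intermediate
30 | silyl ether aldehyde: TBS ether of 29 | O=C[C@@]2(CO[Si](C)(C)C(C)(C)C)[C@@H]1CCC3=C4C(CC3)=C(C(=O)OC)C[C@@]42CN(C(=O)OC(C)(C)C)C1 | intermediate
31 | 3-methylbutan-2-one | CC(C)C(C)=O | starting material
32 | β-hydroxy ketone: C7–CH(OH)–CH2–C(=O)–iPr (carbinol epimers) | CC(C)C(=O)CC(O)[C@@]2(CO[Si](C)(C)C(C)(C)C)[C@@H]1CCC3=C4C(CC3)=C(C(=O)OC)C[C@@]42CN(C(=O)OC(C)(C)C)C1 | intermediate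
33 | mesylate of 32 | CC(C)C(=O)CC(OS(C)(=O)=O)[C@@]2(CO[Si](C)(C)C(C)(C)C)[C@@H]1CCC3=C4C(CC3)=C(C(=O)OC)C[C@@]42CN(C(=O)OC(C)(C)C)C1 | intermediate
34 | E-enone: C7–CH=CH–C(=O)–iPr, dienoate intact | CC(C)C(=O)/C=C/[C@@]2(CO[Si](C)(C)C(C)(C)C)[C@@H]1CCC3=C4C(CC3)=C(C(=O)OC)C[C@@]42CN(C(=O)OC(C)(C)C)C1 | intermediate
35 | saturated keto ester: C15-H and C18-H cis, both on the ring-D face away from C7 | CC(C)C(=O)CC[C@@]2(CO[Si](C)(C)C(C)(C)C)[C@@H]1CCC3=C4[C@H](CC3)[C@H](C(=O)OC)C[C@@]42CN(C(=O)OC(C)(C)C)C1 | intermediate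
36 | amino hydroxy ketone: free NH and CH2OH | CC(C)C(=O)CC[C@@]2(CO)[C@@H]1CCC3=C4[C@H](CC3)[C@H](C(=O)OC)C[C@@]42CNC1 | intermediate
37 | N-methyl amino hydroxy ketone | CC(C)C(=O)CC[C@@]2(CO)[C@@H]1CCC3=C4[C@H](CC3)[C@H](C(=O)OC)C[C@@]42CN(C)C1 | intermediate
38 | cyclic hemiketal (2-hydroxy-2-isopropyl tetrahydropyran spiro at C7) | CC(C)C1(O)CC[C@@]2(CO1)[C@@H]1CCC3=C4[C@H](CC3)[C@H](C(=O)OC)C[C@@]42CN(C)C1 | intermediate
39 | methyl ester of the target | CC(C)C1=CC[C@@]2(CO1)[C@@H]1CCC3=C4[C@H](CC3)[C@H](C(=O)OC)C[C@@]42CN(C)C1 | intermediate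
40 | CNP0237695.1 | CC(C)C1=CC[C@@]2(CO1)[C@@H]1CCC3=C4[C@H](CC3)[C@H](C(=O)O)C[C@@]42CN(C)C1 | target

## Step count and risk

Total: 29 steps. Longest linear sequence: 26 steps (6 → 40, steps 4–29); the enone branch (steps 1–3) joins at step 10.

**Step 12 (McMurry coupling).** The hindered C14 ketone, the neighbouring ester and the silyl ether may lead to over‑reduction or incomplete deoxygenation. The fallback separates C–C bond formation from deoxygenation and sets out from 17. Samarium diiodide (SmI2, THF/tBuOH, −78 °C) effects ketyl–ketone pinacol cyclisation to the cis‑fused ditertiary ring‑C diol F1. 1,1′‑Thiocarbonyldiimidazole (toluene, 110 °C) converts it into the cyclic thionocarbonate F2. 1,3‑Dimethyl‑2‑phenyl‑1,3,2‑diazaphospholidine (40 °C) then effects the stereospecific Corey–Winter elimination, and the fallback returns to the route at 18.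

**Step 21 (facial selectivity at C7).** If electrophiles enter from the piperidine face instead of the cycloheptene face, the order of the two bond formations at C7 is reversed; the fallback sets out from 28. DBU‑catalysed Michael addition of 28 to 4‑methylpent‑1‑en‑3‑one (CC(C)C(=O)C=C) places the oxopentyl chain on that face and leaves CHO as C8, giving the keto aldehyde F3. NaBH(OAc)3 reduces only the aldehyde to the hydroxy ketone F4, and TBSCl/imidazole gives the silyl ether F5. Hydrogenation of F5 under the conditions of step 25 (only the dienoate remains to be reduced) returns to the route at 35.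

**Step 25 (chemo‑ and face‑selective hydrogenation).** The tetrasubstituted enoate may resist hydrogenation or the catalyst may isomerise C13=C14. The fallback replaces H2 addition by hydride conjugate addition and protonation, and sets out from 34. Copper hydride generated from Cu(OAc)2·H2O, 1,2‑bis(diphenylphosphino)benzene and polymethylhydrosiloxane in toluene/tBuOH reduces the enone and adds hydride to C15 of the dienoate from the open face. The resulting silyl ketene acetal is protonated at C18 by tBuOH from the same face, which returns directly to 35; this fallback makes no compound outside the list (F0).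

## Further compounds

F1 | step 12 | cis-fused ring-C 1,2-diol (OH on C13 and C14; ketal, Boc, TBS ether and CO2Me retained) | CC(C)(C)[Si](C)(C)OCCC1(O)CCC2C(C(=O)OC)C[C@@]3(CN(C(=O)OC(C)(C)C)CCC34OCCO4)C12O
F2 | step 12 | cyclic thionocarbonate of F1 | CC(C)(C)[Si](C)(C)OCCC15CCC2C(C(=O)OC)C[C@@]3(CN(C(=O)OC(C)(C)C)CCC34OCCO4)C12OC(=S)O5
F3 | step 21 | keto aldehyde: quaternary C7 with CHO syn to the cycloheptene bridge and CH2CH2C(=O)iPr on the nitrogen side | CC(C)C(=O)CC[C@@]2(C=O)[C@@H]1CCC3=C4C(CC3)=C(C(=O)OC)C[C@@]42CN(C(=O)OC(C)(C)C)C1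
F4 | step 21 | hydroxy ketone from F3 (CH2OH on C7) | CC(C)C(=O)CC[C@@]2(CO)[C@@H]1CCC3=C4C(CC3)=C(C(=O)OC)C[C@@]42CN(C(=O)OC(C)(C)C)C1
F5 | step 21 | TBS ether of F4 (dienoate intact) | CC(C)C(=O)CC[C@@]2(CO[Si](C)(C)C(C)(C)C)[C@@H]1CCC3=C4C(CC3)=C(C(=O)OC)C[C@@]42CN(C(=O)OC(C)(C)C)C1
F0 | step 25 | none | none
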